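The leftover in the theta run was my starting point: at 120 s it read 30 % of target, whereas the coupling partner, the limiting reagent at two per target, allowed 0.475 per starting material, and the readings were still climbing, so I asked first what the clock costs.

| flask | starting material | coupling partner | protic impurity | remark | time |
|---|---|---|---|---|---|
| theta | 30 mM | 0.95 equiv | 3 mM | run made earlier |  |
| beta | 30 mM | 0.47 equiv | 3 mM | run made earlier |  |
| Friday's | 30 mM (fed, over 1.5 min) | 0.950 equiv | 3.00 mM | all else is in the flask from the start; the feed brings no volume worth counting | 2.0 min |
| Monday's | 30 mM (in portions, 4, over 1.5 min) | 0.950 equiv | 3.00 mM | first portion at the start, last at 1.5 min | 2.0 min |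
| Wednesday's | 30 mM | 0.950 equiv | 3.00 mM | everything together at the start | 2.0 min |
| Tuesday's | 30 mM | 0.950 equiv (fed, over 1.5 min) | 3.00 mM | all else is in the flask from the start; the feed brings no volume worth counting | 2.0 min |

| run | time / s | target / % |
|---|---|---|
| theta | 25.0 | 11 |
| theta | 50.0 | 17 |
| theta | 80.0 | 22 |
| theta | 90.0 | 25 |
| theta | 120 | 30 |
| beta | 10.0 | 2 |
| beta | 15.0 | 1 |
| beta | 25.0 | 3 |
| beta | 40.0 | 2 |

(readings scatter by 2 percentage points)

- the numbers in the tables scatter by 2 percentage points (one standard deviation)
- steps under discussion: starting material + coupling partner <-> intermediate A; starting material + coupling partner -> intermediate B; intermediate B <-> intermediate C; coupling partner + intermediate A -> intermediate D; intermediate D -> target; intermediate D <-> intermediate E; intermediate A -> intermediate B; starting material + protic impurity -> quenched substrate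

- the flask that comes out highest in amount of target, in percent of the starting material charged, or "all alike" when all lie within 1.5 percentage points (Friday's / Monday's / Wednesday's / Tuesday's / all alike)
- target at the end, in percent of the starting material charged, Friday's
- target at the end, in percent of the starting material charged, Monday's
- target at the end, in percent of the starting material charged, Wednesday's
- target at the end, in percent of the starting material charged, Tuesday's

Between 25.0 s and 120 s the theta run rose by 0.120 min⁻¹ as a fraction of the charge, a reading that carries the scatter, and since Wednesday's repeats theta, I committed to about 30 % for Wednesday's.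

Next I asked what a feed costs: starting material fed steadily over 1.5 min arrives on average 0.750 min late, and Monday's 4 equal portions have the same mean delay, so I defined the feed toll, that rate times the mean delay, as 9 percentage points, which is larger than the scatter, and I put Friday's and Monday's near 21.0 %.

Last I asked whether Tuesday's pays more: at 25.0 s beta read 3 % against theta's 11 % at the same time, two readings that each carry the scatter of 2 points, which on logarithms give a reading of 1.85 for the apparent order in coupling partner, so I placed Tuesday's, whose coupling partner comes in over 1.5 min, below 21.0 %.

The forecast differed from my reckoning on Friday's and Monday's, with Friday's on top at 38 %, Monday's 35 %, Wednesday's 30 % and Tuesday's 8 %, and of the gain it expected in Friday's it said “Late feed and time limits cap it”.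

Wednesday's came out highest at 28.6 %, with Friday's at 23.4 %, Monday's at 23.7 % and Tuesday's at 17.8 %.

    starting material + coupling partner ⇌ intermediate A (K = 120 M⁻¹, k = 3.00 M⁻¹ s⁻¹)
    starting material + coupling partner → intermediate B (k = 0.550 M⁻¹ s⁻¹)
    intermediate B ⇌ intermediate C (K = 10.0, k = 0.0250 s⁻¹)
    coupling partner + intermediate A → intermediate D (k = 30.0 M⁻¹ s⁻¹)
    intermediate D → target (k = 0.140 s⁻¹)
    intermediate D ⇌ intermediate E (K = 9.00, k = 0.500 s⁻¹)
    intermediate A → intermediate B (k = 0.0540 s⁻¹)
    starting material + protic impurity → quenched substrate (k = 240 M⁻¹ s⁻¹)

Left until 20.0 min, Friday's stood at 37.6 % against Wednesday's 37.3 %. Friday's paid 5.2 points at the asked time, against my toll of 9 points. The same rate over the 70.0 s missing from Wednesday's read at 50 s gives 14 points, and that neighbour stood at 18.0 %, 11 points below Wednesday's.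

The earlier runs and the new flask were computed on assumed constants; noise was put on by code.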